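The complex with two exchanged is the product we count, and the incoming ligand that makes it also destroys it.

- the best flask by share of complex with two exchanged in complex with two exchanged plus over-reaction product; "all alike" if 1.5 percentage points covers them all (south-east / south-west / west / south / all alike)
- share of complex with two exchanged in complex with two exchanged plus over-reaction product at the end, south-east
- share of complex with two exchanged in complex with two exchanged plus over-reaction product at the end, south-west
- share of complex with two exchanged in complex with two exchanged plus over-reaction product at the end, west
- share of complex with two exchanged in complex with two exchanged plus over-reaction product at the end, south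

| flask | starting complex | incoming ligand | temperature | time | remark |
|---|---|---|---|---|---|
| south-east | 0.050 M (in portions, 2, over 8.0 s) | 0.0475 M | 60 °C | 10 s | first portion at the start, last at 8.0 s |
| south-west | 0.050 M (fed, over 8.0 s) | 0.0475 M |  | 10 s | the addition at 20 °C, then warmed to 60 °C; the feed brings no volume worth counting |
| west | 0.050 M | 0.0475 M (fed, over 8.0 s) | 60 °C | 10 s | all else is in the flask from the start; the feed brings no volume worth counting |
| south | 0.050 M (fed, over 8.0 s) | 0.0475 M | 60 °C | 10 s | all else is in the flask from the start; the feed brings no volume worth counting |

    starting complex + incoming ligand → leaving ligand + complex with one exchanged (k1 = 3.90 M⁻¹ s⁻¹, Ea1 = 53.0 kJ mol⁻¹)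
    complex with one exchanged + incoming ligand → leaving ligand + complex with two exchanged (k2 = 6.74 M⁻¹ s⁻¹, Ea2 = 39.0 kJ mol⁻¹)
    2 starting complex → self-condensation product (k3 = 0.263 M⁻¹ s⁻¹, Ea3 = 61.0 kJ mol⁻¹)
    complex with two exchanged + incoming ligand → over-reaction product (k4 = 4.34 M⁻¹ s⁻¹, Ea4 = 50.0 kJ mol⁻¹)
    (constants at 60 °C)

- percentages count the starting complex that a species holds: one self-condensation product counts as two
- a step written with two of one species runs at k times the square of its concentration and takes two of it each time
- constants are those at 60 °C; use the activation energies for any other temperature

My colleague and I dispute this. He writes the rates of the second exchange and of the over-reaction side by side. [incoming ligand] stands in both, so it cancels from their ratio. What remains is the selectivity factor, 1.55 at 60 °C, and a recipe held at that temperature does not change it. He sets south-west's cold addition aside and therefore expects "all alike".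

I answer that his ratio also holds [complex with one exchanged] over [complex with two exchanged], and that this moves as a complex meets ligand. So I count exposure, the time integral of [incoming ligand] that a portion of complex has met. For a portion charged at once, at constant temperature and small exposure, complex with two exchanged grows as the square of exposure and over-reaction product as its cube. Their ratio is then exposure times the spending coefficient 1.45 M⁻¹ s⁻¹, and the share is one over one plus that product.

South-west is fed cold, and I set that stage aside, counting only the 2.00 s after warming. At full charge the exposure is 0.0950 M·s, which gives 87.9%. I put that back and go round once more. Starting complex takes ligand in a roughly pseudo-first-order way, removing a fraction 0.390 over this time. Mean [incoming ligand] is lower by half of that, so the exposure is 0.0765 M·s and the share is 90.0%.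

For the oldest complex in south-east and south, exposure at full charge is 0.475 M·s. In west, where the ligand arrives gradually, it is 0.285 M·s, which is smaller. These lie beyond small exposure, so I commit to an order, not to shares. South-west has the lowest exposure, and my best flask is south-west.

The forecast takes my side: best south-west, with south-east 65%, south-west 91% (range 87% to 94%), west 83% and south 72%. Its south-west stands slightly above mine. Its ground: “the share stays high where little complex with two exchanged has had time to meet free incoming ligand”.

The simulation gives south-east 62.7%, south-west 86.9%, west 77.5% and south 69.8%, so south-west is best, 24 percentage points above south-east, far beyond the margin of 1.5 points. My colleague's view comes nearer late: at 100 s, with incoming ligand at 0% in south-west, south-west stands at 68.8% and south-east at 58.5%, a gap of 10 points. South-west's ligand readings after warming, 94.0% to 61.7%, give an exposure of 0.0739 M·s, and g turns that into 90.3%. Read at 15 s, the same flask has ligand at 21.1%, an exposure of 0.191 M·s, and g gives 78.3%, against a reading of 75.1%.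

The constants were chosen freely; the run is a simulation.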